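A direct plan would build methyl 2,4-dihydroxy-6-pentylbenzoate A1 by Michael–Dieckmann condensation and aromatization.
Benzylation at O-4, methylation at O-2 and saponification would turn A1 into the acid half, 4-(benzyloxy)-2-methoxy-6-pentylbenzoic acid A2.
Debenzylation of half of A2 and benzylation of its carboxyl group would give the phenol half, benzyl 4-hydroxy-2-methoxy-6-pentylbenzoate A3.
A mixed-anhydride esterification of A2 with A3 would give the dibenzyl depside benzyl 4-{[4-(benzyloxy)-2-methoxy-6-pentylbenzoyl]oxy}-2-methoxy-6-pentylbenzoate A4, and hydrogenolysis of A4 would end the route.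
Weak: the five protecting-group operations from A1 to A3 would form no skeletal bond and would only tell two phenol oxygens apart.
Weak: the hydrolysis of the di-ortho-substituted ester on the way to A2 would need hot concentrated hydroxide in a dipolar aprotic solvent and would risk decarboxylation of an electron-rich acid.
Weak: the esterification that leads to A4 would close the depside bond last, at a hindered acid on the most precious material, where C-acylation of the phenol ring competes.

**Plan of the new route**
Each ring of the target (ring A, the acyl ring with the free 4-OH; ring B, the ring with CO2H) is a benzene with the carboxyl carbon on C1, OMe on C2, oxygen on C4 and pentyl on C6: C1 and C6 are the triple bond of an oct-2-ynoate, and C2–C5 are the four carbons of 1,1-dimethoxy-3-(trimethylsilyloxy)buta-1,3-diene.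
The retrosynthesis cuts C1–C2 and C5–C6 of ring A, then the ester C–O bond (now at an unhindered alkynoic acid), then C1–C2 and C5–C6 of ring B.
Forward, ring B arises first by cycloaddition–aromatization, its phenol is acylated with oct-2-ynoic acid, and ring A arises last, directly on the finished depside ester.
The ketene acetal carbon of the diene becomes C2–OMe and the silyloxy carbon becomes C4–OH, so the two oxygens of each ring differ from the start. No benzyl/methyl shuffle and no hindered saponification are needed.
No di-ortho-substituted benzoic acid is ever activated; one allyl ester is the only protecting group.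

Key step: step 6

Remark: 1,1-dimethoxyethene and oct-2-ynoic acid are taken as purchasable reagents, and the target is achiral, so no configuration has to be set.

Step 1
Reactants: 1 1,1-dimethoxyethene (2.1 equiv); 2 acetyl chloride
Product: 3 4,4-dimethoxybut-3-en-2-one
Conditions: Et2O, 0 °C to rt, 12 h; distil under reduced pressure
Reagents that add atoms: none
Why: C-acylation of a ketene acetal, in which the nucleophilic CH2 of 1 attacks the acid chloride and the dimethoxycarbenium ion loses a proton, while the second equivalent of 1 takes up the HCl as methyl acetate and chloromethane, so that no amine (which would turn acetyl chloride into ketene) is needed.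

Step 2
Reactants: 3 4,4-dimethoxybut-3-en-2-one
Product: 4 1,1-dimethoxy-3-(trimethylsilyloxy)buta-1,3-diene
Conditions: TMSCl (1.3 equiv), Et3N (1.5 equiv), ZnCl2 (3 mol %), toluene, 40 °C, 12 h; filter under N2, distil under reduced pressure
Reagents that add atoms: chlorotrimethylsilane, C[Si](C)(C)Cl
Why: Silyl enol ether formation by soft enolization, in which the methyl group is the only enolizable position of the acylketene acetal, so that only the cross-conjugated 2-silyloxydiene can form.

Step 3
Reactants: 5 oct-2-ynoic acid
Product: 6 allyl oct-2-ynoate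
Conditions: allyl bromide (1.2 equiv), KHCO3 (1.5 equiv), DMF, rt
Reagents that add atoms: allyl bromide, C=CCBr
Why: SN2 O-alkylation of the carboxylate, with hydrogencarbonate too weak a base to isomerize the alk-2-ynoate to an allenoate.

Step 4
Reactants: 6 allyl oct-2-ynoate; 4 1,1-dimethoxy-3-(trimethylsilyloxy)buta-1,3-diene (2.5 equiv)
Product: 9 allyl 4-hydroxy-2-methoxy-6-pentylbenzoate, via cyclohexa-1,4-diene cycloadduct 7 (not isolated), via aryl trimethylsilyl ether 8 (not isolated)
Conditions: xylene, 140 °C, sealed tube, 24 h; then 0.1 M HCl, THF, rt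
Reagents that add atoms: none
Why: Diels–Alder cycloaddition of an alk-2-ynoate to a 1,1-dimethoxy-3-silyloxydiene followed by aromatization through loss of methanol, the nucleophilic CH2 terminus of the diene bonding to the β-carbon of the ynoate so that OMe comes ortho and the later phenol oxygen para to the ester, after which dilute acid cleaves the aryl silyl ether.

Step 5
Reactants: 9 allyl 4-hydroxy-2-methoxy-6-pentylbenzoate; 5 oct-2-ynoic acid (1.2 equiv)
Product: 11 allyl 2-methoxy-4-(oct-2-ynoyloxy)-6-pentylbenzoate, via O-(oct-2-ynoyl)-N,N'-dicyclohexylisourea 10 (not isolated)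
Conditions: DCC (1.2 equiv), DMAP (5 mol %), CH2Cl2, 0 °C to rt
Reagents that add atoms: none
Why: Steglich esterification, in which the unhindered alkynoic acid is activated as its O-acylisourea and passed by DMAP to the acidic, unhindered 4-hydroxyl of 9 at low temperature, where conjugate addition to the triple bond should not compete and the hindered allyl ester is untouched.

Step 6
Reactants: 11 allyl 2-methoxy-4-(oct-2-ynoyloxy)-6-pentylbenzoate; 4 1,1-dimethoxy-3-(trimethylsilyloxy)buta-1,3-diene (3 equiv)
Product: 14 allyl 4-[(4-hydroxy-2-methoxy-6-pentylbenzoyl)oxy]-2-methoxy-6-pentylbenzoate, via cyclohexa-1,4-diene cycloadduct 12 (not isolated), via aryl trimethylsilyl ether 13 (not isolated)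
Conditions: toluene, 110 °C, sealed tube, 24 h; then 0.1 M HCl, THF, 0 °C to rt
Reagents that add atoms: none
Why: The electron-rich diene 4 adds to the electron-poor triple bond of the aryl alk-2-ynoate in a [4+2] cycloaddition (concerted and asynchronous, or stepwise through Michael attack of the CH2 terminus and closure of the zwitterion, both leading to 12), the gem-dimethoxy carbon of 12 then loses methanol in a 1,4-elimination to give the arene 13, and dilute acid cleaves the silyl ether. The closest known reaction type is the Diels–Alder/aromatization of 1,1-dimethoxy-3-silyloxybutadienes with alkyl alk-2-ynoates to 4-hydroxy-2-methoxy-6-alkylbenzoates, and an aryl ester only lowers the LUMO of the dienophile further. Ring A is closed by an intermolecular [4+2] annulation that forms its C1–C2 and C5–C6 bonds in one operation, and the aromatization makes the closure irreversible. No stereocentre has to be controlled, since both sp3 ring carbons of 12 become arene carbons. The one regiochemistry needed, OMe next to the depside carbonyl, is secured electronically: the most nucleophilic diene carbon (the CH2 terminus, activated by the silyloxy group and vinylogously by both methoxy groups) bonds to the β-carbon of the ynoate and the ketene acetal carbon to the α-carbon. The chemoselectivity needed, that the diene spares the aryl and allyl ester carbonyls, is secured by heating without any Lewis acid, under which a ketene acetal does not acylate at an ester.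

Step 7
Reactants: 14 allyl 4-[(4-hydroxy-2-methoxy-6-pentylbenzoyl)oxy]-2-methoxy-6-pentylbenzoate
Product: 15 4-O-demethylplanaic acid
Conditions: Pd(PPh3)4 (5 mol %), N-methylaniline (3 equiv), THF, rt; then cold 0.5 M HCl work-up
Reagents that add atoms: none
Why: Tsuji–Trost deallylation, in which zerovalent palladium ionizes the allyl ester to a π-allyl complex and the carboxylate, and N-methylaniline takes up the allyl group while being too weak a nucleophile to attack the hindered depside ester, so that the acid should be set free under neutral conditions that spare the aryl ester, the methyl ethers and the phenol.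

**Compound list**
1 | 1,1-dimethoxyethene | C=C(OC)OC | starting material
2 | acetyl chloride | CC(=O)Cl | starting material
3 | 4,4-dimethoxybut-3-en-2-one | CC(=O)C=C(OC)OC | intermediate
4 | 1,1-dimethoxy-3-(trimethylsilyloxy)buta-1,3-diene | C=C(O[Si](C)(C)C)C=C(OC)OC | intermediate
5 | oct-2-ynoic acid | CCCCCC#CC(=O)O | starting material
6 | allyl oct-2-ynoate | CCCCCC#CC(=O)OCC=C | intermediate
7 | allyl 6,6-dimethoxy-2-pentyl-4-(trimethylsilyloxy)cyclohexa-1,4-diene-1-carboxylate | CCCCCC1=C(C(=O)OCC=C)C(OC)(OC)C=C(O[Si](C)(C)C)C1 | intermediate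
8 | allyl 2-methoxy-6-pentyl-4-(trimethylsilyloxy)benzoate | CCCCCc1cc(O[Si](C)(C)C)cc(OC)c1C(=O)OCC=C | intermediate
9 | allyl 4-hydroxy-2-methoxy-6-pentylbenzoate | CCCCCc1cc(O)cc(OC)c1C(=O)OCC=C | intermediate
10 | O-(oct-2-ynoyl)-N,N'-dicyclohexylisourea | CCCCCC#CC(=O)OC(=NC1CCCCC1)NC1CCCCC1 | intermediate
11 | allyl 2-methoxy-4-(oct-2-ynoyloxy)-6-pentylbenzoate | CCCCCC#CC(=O)Oc1cc(CCCCC)c(C(=O)OCC=C)c(OC)c1 | intermediate
12 | allyl 4-{[6,6-dimethoxy-2-pentyl-4-(trimethylsilyloxy)cyclohexa-1,4-diene-1-carbonyl]oxy}-2-methoxy-6-pentylbenzoate | CCCCCC1=C(C(=O)Oc2cc(CCCCC)c(C(=O)OCC=C)c(OC)c2)C(OC)(OC)C=C(O[Si](C)(C)C)C1 | intermediate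
13 | allyl 2-methoxy-4-{[2-methoxy-6-pentyl-4-(trimethylsilyloxy)benzoyl]oxy}-6-pentylbenzoate | CCCCCc1cc(O[Si](C)(C)C)cc(OC)c1C(=O)Oc1cc(CCCCC)c(C(=O)OCC=C)c(OC)c1 | intermediate
14 | allyl 4-[(4-hydroxy-2-methoxy-6-pentylbenzoyl)oxy]-2-methoxy-6-pentylbenzoate | CCCCCc1cc(O)cc(OC)c1C(=O)Oc1cc(CCCCC)c(C(=O)OCC=C)c(OC)c1 | intermediate
15 | 4-O-demethylplanaic acid (4-[(4-hydroxy-2-methoxy-6-pentylbenzoyl)oxy]-2-methoxy-6-pentylbenzoic acid) | CCCCCc1cc(OC(=O)c2c(CCCCC)cc(O)cc2OC)cc(OC)c1C(=O)O | target

Total step count: 7. Longest linear sequence: 6 steps (steps 1, 2, 4, 5, 6 and 7).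

**Steps most likely to fail**

Step 6. The cycloaddition may be slower than oligomerization and desilylation of the diene, or the ketene acetal may be acylated by the activated aryl ester with loss of ring B as its phenol. The fallback sets out from 9 and comes back at 14; ring A is made as a separate acid from the ring that step 4 already delivers and is attached as an acid chloride. Part of 9 would be silylated (TBSCl, imidazole, DMF) to allyl 4-(tert-butyldimethylsilyloxy)-2-methoxy-6-pentylbenzoate F1. The allyl ester would be removed (Pd(PPh3)4, N-methylaniline, THF) to give 4-(tert-butyldimethylsilyloxy)-2-methoxy-6-pentylbenzoic acid F2. This would be turned under neutral conditions with 1-chloro-N,N,2-trimethylprop-1-en-1-amine (CH2Cl2, rt) into 4-(tert-butyldimethylsilyloxy)-2-methoxy-6-pentylbenzoyl chloride F3. Acylation of a second portion of 9 (Et3N, DMAP, CH2Cl2, rt to 40 °C) should give allyl 4-{[4-(tert-butyldimethylsilyloxy)-2-methoxy-6-pentylbenzoyl]oxy}-2-methoxy-6-pentylbenzoate F4, and HF·pyridine in THF at 0 °C would remove the silyl group to give 14.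

Step 4. The β-pentyl alkyl ynoate is the least reactive dienophile of the route, and the diene may decompose at the temperature needed before it adds. The fallback sets out from diene 4 and purchasable oct-2-ynal and comes back at 9; the ring is made at the aldehyde oxidation level, where the dienophile is far more electrophilic. Oct-2-ynal and 4 (toluene, 60 °C) should give the cycloadduct 6,6-dimethoxy-2-pentyl-4-(trimethylsilyloxy)cyclohexa-1,4-diene-1-carbaldehyde F5. This should lose methanol to the silyl ether 2-methoxy-6-pentyl-4-(trimethylsilyloxy)benzaldehyde F6, and dilute HCl would give 4-hydroxy-2-methoxy-6-pentylbenzaldehyde F7. Lindgren–Pinnick oxidation (NaClO2, NaH2PO4, 2-methylbut-2-ene, tBuOH/H2O) would give 4-hydroxy-2-methoxy-6-pentylbenzoic acid F8. Carboxylate-selective allylation (allyl bromide, KHCO3, DMF, rt) returns to 9.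

Step 1. The dimethoxycarbenium intermediate may be demethylated by chloride, with loss of chloromethane to a β-keto ester, faster than it loses a proton. The fallback sets out from 2 and comes back at 3; the two methoxy groups are introduced by substitution instead. Addition of acetyl chloride 2 to 1,1-dichloroethene (AlCl3, CH2Cl2, 0 °C) would give 4,4,4-trichlorobutan-2-one F9, from which Et3N removes HCl to give 4,4-dichlorobut-3-en-2-one F10. Two addition–elimination steps with NaOMe (2.1 equiv, MeOH, 0 °C), the first leading to 4-chloro-4-methoxybut-3-en-2-one F11 (transient, either geometry), would replace both chlorines and give 3.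

**Further compounds**
F1 | step 6 | allyl 4-(tert-butyldimethylsilyloxy)-2-methoxy-6-pentylbenzoate | CCCCCc1cc(O[Si](C)(C)C(C)(C)C)cc(OC)c1C(=O)OCC=C
F2 | step 6 | 4-(tert-butyldimethylsilyloxy)-2-methoxy-6-pentylbenzoic acid | CCCCCc1cc(O[Si](C)(C)C(C)(C)C)cc(OC)c1C(=O)O
F3 | step 6 | 4-(tert-butyldimethylsilyloxy)-2-methoxy-6-pentylbenzoyl chloride | CCCCCc1cc(O[Si](C)(C)C(C)(C)C)cc(OC)c1C(=O)Cl
F4 | step 6 | allyl 4-{[4-(tert-butyldimethylsilyloxy)-2-methoxy-6-pentylbenzoyl]oxy}-2-methoxy-6-pentylbenzoate | CCCCCc1cc(O[Si](C)(C)C(C)(C)C)cc(OC)c1C(=O)Oc1cc(CCCCC)c(C(=O)OCC=C)c(OC)c1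
F5 | step 4 | 6,6-dimethoxy-2-pentyl-4-(trimethylsilyloxy)cyclohexa-1,4-diene-1-carbaldehyde | CCCCCC1=C(C=O)C(OC)(OC)C=C(O[Si](C)(C)C)C1
F6 | step 4 | 2-methoxy-6-pentyl-4-(trimethylsilyloxy)benzaldehyde | CCCCCc1cc(O[Si](C)(C)C)cc(OC)c1C=O
F7 | step 4 | 4-hydroxy-2-methoxy-6-pentylbenzaldehyde | CCCCCc1cc(O)cc(OC)c1C=O
F8 | step 4 | 4-hydroxy-2-methoxy-6-pentylbenzoic acid | CCCCCc1cc(O)cc(OC)c1C(=O)O
F9 | step 1 | 4,4,4-trichlorobutan-2-one | CC(=O)CC(Cl)(Cl)Cl
F10 | step 1 | 4,4-dichlorobut-3-en-2-one | CC(=O)C=C(Cl)Cl
F11 | step 1 | 4-chloro-4-methoxybut-3-en-2-one | CC(=O)C=C(Cl)OC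
A1 | direct plan | methyl 2,4-dihydroxy-6-pentylbenzoate | CCCCCc1cc(O)cc(O)c1C(=O)OC
A2 | direct plan | 4-(benzyloxy)-2-methoxy-6-pentylbenzoic acid | CCCCCc1cc(OCc2ccccc2)cc(OC)c1C(=O)O
A3 | direct plan | benzyl 4-hydroxy-2-methoxy-6-pentylbenzoate | CCCCCc1cc(O)cc(OC)c1C(=O)OCc1ccccc1
A4 | direct plan | benzyl 4-{[4-(benzyloxy)-2-methoxy-6-pentylbenzoyl]oxy}-2-methoxy-6-pentylbenzoate | CCCCCc1cc(OC(=O)c2c(CCCCC)cc(OCc3ccccc3)cc2OC)cc(OC)c1C(=O)OCc1ccccc1
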